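**Plan** (ring locants as in the target name: C1 bears the chain, C2 = CMe2, C3 = CHBr, C6 = C=CH2; chain locants C1 = CH2Br to C5)
Retrosynthetic cuts, in order: chain C2 carbinol and C1 (CBS reduction of a bromomethyl (Z)-enone made from a Weinreb amide and LiCH2Br); chain C3=C4 (Still–Gennari); ring C3–Br (Appel inversion of a ring alcohol); ring bond C5–C6 (hydroboration/intramolecular B-alkyl Suzuki–Miyaura coupling); ring bond C1–C2, the CH–CMe2 bond (Ir-catalysed allylic alkylation).
Forward: an (E)-allyl carbonate and the silyl ketene acetal of methyl isobutyrate are joined at the tertiary/quaternary bond; the vinyl group becomes a 2-iodoalkene and the ester a vinyl carbinol; the cyclohexane is closed in one pot; the ring bromide and then the side chain follow.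
Stereochemistry: ring C1 from the chiral Ir catalyst; ring C3 from a CBS reduction of the acyclic vinyl ketone, then inverted by bromide; the (Z)-alkene from the Still–Gennari olefination; chain C2 from a second CBS reduction.
Enabling feature: the ring has an exocyclic C6=CH2 next to an unsubstituted C5H2, and C5–C4–C3 ends at the heteroatom-bearing C3. So C6 maps onto an alkenyl iodide and C3–C4–C5 onto a vinyl carbinol whose anti-Markovnikov borane sits on C5, with the C2 gem-dimethyl group in the tether favouring six-membered closure. Ring and methylidene arise together and no stereocentre is touched.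

Key step: step 12

Assumption: the (Sa,S,S)-ligand of step 5 is taken to give the (3R)-ester; if the first run shows the opposite sense, the mirror-image ligand is used and nothing else changes.

**Step 1**
Reactants: 1 but-3-yn-1-ol; 2 tert-butylchlorodiphenylsilane
Product: 3 tert-butyl(but-3-yn-1-yloxy)diphenylsilane
Conditions: imidazole, DMF, 0 °C → rt
Reagents that add atoms: tert-butylchlorodiphenylsilane, CC(C)(C)[Si](Cl)(c1ccccc1)c1ccccc1
Why: Imidazole-mediated silylation of the primary alcohol (silyl ether protection) should be clean, and this bulky silyl group is chosen to outlast the haloboration, AlMe3, aqueous base and the Appel step.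

**Step 2**
Reactants: 3 tert-butyl(but-3-yn-1-yloxy)diphenylsilane; 4 paraformaldehyde
Product: 6 5-[(tert-butyldiphenylsilyl)oxy]pent-2-yn-1-ol, via lithium acetylide 5 (not isolated)
Conditions: n-BuLi, THF, −78 °C; then (CH2O)n, −78 °C → rt; aq. NH4Cl
Reagents that add atoms: formaldehyde (as paraformaldehyde), C=O
Why: Deprotonation of the terminal alkyne and addition of the lithium acetylide to formaldehyde (acetylide hydroxymethylation) should give the propargylic alcohol without touching the silyl ether.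

**Step 3**
Reactants: 6 5-[(tert-butyldiphenylsilyl)oxy]pent-2-yn-1-ol
Product: 7 (2E)-5-[(tert-butyldiphenylsilyl)oxy]pent-2-en-1-ol
Conditions: NaAlH2(OCH2CH2OMe)2, THF, 0 °C → rt; aq. potassium sodium tartrate
Reagents that add atoms: none
Why: Alkoxide-directed trans-hydroalumination of the propargylic alcohol and protonolysis of the vinylalane should give the (E)-allylic alcohol as the only alkene isomer.

**Step 4**
Reactants: 7 (2E)-5-[(tert-butyldiphenylsilyl)oxy]pent-2-en-1-ol; 8 methyl chloroformate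
Product: 9 (2E)-5-[(tert-butyldiphenylsilyl)oxy]pent-2-en-1-yl methyl carbonate
Conditions: pyridine, CH2Cl2, 0 °C
Reagents that add atoms: methyl chloroformate, COC(=O)Cl
Why: Acylation of the primary allylic alcohol with a chloroformate (carbonate formation) installs a leaving group that releases methoxide, the activator of the silyl ketene acetal in the next step.

**Step 5**
Reactants: 9 (2E)-5-[(tert-butyldiphenylsilyl)oxy]pent-2-en-1-yl methyl carbonate; 10 1-methoxy-2-methyl-1-(trimethylsilyloxy)prop-1-ene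
Product: 11 methyl (3R)-3-{2-[(tert-butyldiphenylsilyl)oxy]ethyl}-2,2-dimethylpent-4-enoate
Conditions: [Ir(cod)Cl]2 (2 mol %), (Sa,S,S)-O,O′-(1,1′-binaphthalene-2,2′-diyl) N,N-bis(1-phenylethyl)phosphoramidite (4 mol %, cyclometalated with n-PrNH2), THF, rt → 40 °C
Reagents that add atoms: 1-methoxy-2-methyl-1-(trimethylsilyloxy)prop-1-ene, COC(O[Si](C)(C)C)=C(C)C
Why: Iridium-catalysed branched-selective asymmetric allylic alkylation with a silyl ketene acetal: ionisation of the carbonate gives an allyliridium complex and methoxide, which activates the ketene acetal, and the fully substituted enolate carbon should attack the substituted allyl terminus on the face fixed by the phosphoramidite, forming the CH–CMe2 bond and the (3R) centre that becomes ring C1.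

**Step 6**
Reactants: 11 methyl (3R)-3-{2-[(tert-butyldiphenylsilyl)oxy]ethyl}-2,2-dimethylpent-4-enoate; 12 ozone
Product: 14 methyl (3S)-5-[(tert-butyldiphenylsilyl)oxy]-3-formyl-2,2-dimethylpentanoate, via ozonide 13 (not isolated)
Conditions: O3, CH2Cl2, −78 °C; then PPh3, −78 °C → rt
Reagents that add atoms: ozone, [O-][O+]=O
Why: Ozonolysis with reductive work-up should cleave the only C=C bond to the aldehyde under neutral conditions, so the adjacent tertiary centre keeps its configuration (the descriptor changes only through the priority rules).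

**Step 7**
Reactants: 14 methyl (3S)-5-[(tert-butyldiphenylsilyl)oxy]-3-formyl-2,2-dimethylpentanoate; 15 dimethyl (1-diazo-2-oxopropyl)phosphonate
Product: 16 methyl (3R)-5-[(tert-butyldiphenylsilyl)oxy]-3-ethynyl-2,2-dimethylpentanoate
Conditions: K2CO3, MeOH, 0 °C → rt
Reagents that add atoms: dimethyl (1-diazo-2-oxopropyl)phosphonate, COP(=O)(OC)C(=[N+]=[N-])C(C)=O
Why: Ohira–Bestmann (Seyferth–Gilbert) homologation converts the aldehyde into the terminal alkyne under mild carbonate/methanol conditions, and the α-centre, flanked by a quaternary carbon, should enolise too slowly to epimerise.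

**Step 8**
Reactants: 16 methyl (3R)-5-[(tert-butyldiphenylsilyl)oxy]-3-ethynyl-2,2-dimethylpentanoate; 17 9-iodo-9-borabicyclo[3.3.1]nonane
Product: 19 methyl (3S)-3-{2-[(tert-butyldiphenylsilyl)oxy]ethyl}-4-iodo-2,2-dimethylpent-4-enoate, via iodovinylborane 18 (not isolated)
Conditions: pentane/CH2Cl2, −20 → 0 °C; then AcOH, 0 °C
Reagents that add atoms: 9-iodo-9-borabicyclo[3.3.1]nonane, IB1C2CCCC1CCC2
Why: syn-Iodoboration of the terminal alkyne places boron on the terminal and iodine on the internal carbon, and protodeboronation with acetic acid should give the 2-iodoalk-1-ene (net Markovnikov hydroiodination) without affecting the ester or the silyl ether.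

**Step 9**
Reactants: 19 methyl (3S)-3-{2-[(tert-butyldiphenylsilyl)oxy]ethyl}-4-iodo-2,2-dimethylpent-4-enoate; 20 N,O-dimethylhydroxylamine hydrochloride
Product: 21 (3S)-3-{2-[(tert-butyldiphenylsilyl)oxy]ethyl}-4-iodo-N-methoxy-N,2,2-trimethylpent-4-enamide
Conditions: AlMe3, CH2Cl2, 0 → 40 °C
Reagents that add atoms: N,O-dimethylhydroxylamine hydrochloride, CNOC.Cl
Why: Aluminium amide aminolysis of the ester (Weinreb amide formation) should overcome the hindrance of the α-quaternary ester on warming and leaves the alkenyl iodide and the silyl ether intact.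

**Step 10**
Reactants: 21 (3S)-3-{2-[(tert-butyldiphenylsilyl)oxy]ethyl}-4-iodo-N-methoxy-N,2,2-trimethylpent-4-enamide; 22 vinylmagnesium bromide
Product: 23 (5S)-5-{2-[(tert-butyldiphenylsilyl)oxy]ethyl}-6-iodo-4,4-dimethylhepta-1,6-dien-3-one
Conditions: THF, −20 → 0 °C; inverse quench into cold 1 M HCl
Reagents that add atoms: vinylmagnesium bromide, C=C[Mg]Br
Why: Addition of the vinyl Grignard reagent stops at the chelated tetrahedral intermediate (Weinreb ketone synthesis), and the inverse acidic quench should keep the released amine from adding to the vinyl ketone.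

**Step 11**
Reactants: 23 (5S)-5-{2-[(tert-butyldiphenylsilyl)oxy]ethyl}-6-iodo-4,4-dimethylhepta-1,6-dien-3-one
Product: 24 (3R,5S)-5-{2-[(tert-butyldiphenylsilyl)oxy]ethyl}-6-iodo-4,4-dimethylhepta-1,6-dien-3-ol
Conditions: (S)-2-methyl-CBS-oxazaborolidine (1.0 equiv), catecholborane, toluene, −78 → −40 °C; MeOH
Reagents that add atoms: none
Why: Corey–Bakshi–Shibata reduction with catecholborane, in which the quaternary CMe2 flank is the large and the vinyl group the small substituent, so the (S)-oxazaborolidine should deliver hydride to the face that gives the (3R)-carbinol (catalyst control, 1,2-reduction at low temperature).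

**Step 12**
Reactants: 24 (3R,5S)-5-{2-[(tert-butyldiphenylsilyl)oxy]ethyl}-6-iodo-4,4-dimethylhepta-1,6-dien-3-ol; 25 9-borabicyclo[3.3.1]nonane (9-BBN)
Product: 27 (1R,3R)-3-{2-[(tert-butyldiphenylsilyl)oxy]ethyl}-2,2-dimethyl-4-methylidenecyclohexan-1-ol, via B-alkyl-9-BBN borane 26 (not isolated)
Conditions: 9-BBN (2.5 equiv), THF, 0 °C → rt; then slow addition to Pd(dppf)Cl2 (10 mol %), AsPh3 (10 mol %), aq. K3PO4, DMF, 50 °C (high dilution)
Reagents that add atoms: none
Why: 9-BBN first turns the carbinol O–H into a borinate (loss of H2) and then adds anti-Markovnikov to the monosubstituted vinyl group to give the primary B-alkyl-9-BBN 26; after oxidative addition of the 2-iodoalkene to zerovalent palladium the base-activated borane transmetalates intramolecularly and reductive elimination forms the C(sp3)–C(sp2) ring bond between the methylidene-bearing carbon and its CH2 neighbour. The closest known reaction type is the one-pot hydroboration/intramolecular B-alkyl Suzuki–Miyaura coupling of 2-halo-1,6-dienes to methylenecycloalkanes. The six-membered carbocycle is closed by reductive elimination from a seven-membered palladacycle, exo with respect to the iodoalkene, so the C=CH2 bond ends exocyclic. No stereocentre is formed or touched: the carbinol carbon and the tertiary CH are spectators and the borinate is hydrolysed on work-up. The step needs chemoselective hydroboration (9-BBN should take the unhindered vinyl group far faster than the electron-poor 1,1-disubstituted iodoalkene), terminal regioselectivity (steric demand of 9-BBN) and ring closure over oligomerisation (high dilution and the gem-dimethyl group in the tether), while dppf should favour reductive elimination over β-hydride elimination.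

**Step 13**
Reactants: 27 (1R,3R)-3-{2-[(tert-butyldiphenylsilyl)oxy]ethyl}-2,2-dimethyl-4-methylidenecyclohexan-1-ol; 28 tetrabromomethane
Product: 29 tert-butyl{2-[(1R,3S)-3-bromo-2,2-dimethyl-6-methylidenecyclohexyl]ethoxy}diphenylsilane
Conditions: PPh3, CBr4, toluene, 0 → 60 °C
Reagents that add atoms: tetrabromomethane, BrC(Br)(Br)Br
Why: Appel reaction, in which the oxyphosphonium salt of the conformer with axial oxygen is displaced by bromide with inversion (SN2) along the equatorial trajectory, which should place bromine equatorial and cis to the side chain, a conversion of the kind used on 2,2-dimethylcyclohexanols of brominated terpenoids.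

**Step 14**
Reactants: 29 tert-butyl{2-[(1R,3S)-3-bromo-2,2-dimethyl-6-methylidenecyclohexyl]ethoxy}diphenylsilane
Product: 30 2-[(1R,3S)-3-bromo-2,2-dimethyl-6-methylidenecyclohexyl]ethan-1-ol
Conditions: Bu4NF, AcOH, THF, 0 °C → rt
Reagents that add atoms: none
Why: Fluoride-mediated cleavage of the silyl ether (desilylation), buffered with acetic acid so that the secondary bromide is not exposed to basic fluoride.

**Step 15**
Reactants: 30 2-[(1R,3S)-3-bromo-2,2-dimethyl-6-methylidenecyclohexyl]ethan-1-ol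
Product: 31 [(1R,3S)-3-bromo-2,2-dimethyl-6-methylidenecyclohexyl]acetaldehyde
Conditions: Dess–Martin periodinane, CH2Cl2, 0 °C → rt
Reagents that add atoms: none
Why: Dess–Martin oxidation of the primary alcohol to the aldehyde under near-neutral conditions should leave the exocyclic alkene and the bromide untouched.

**Step 16**
Reactants: 31 [(1R,3S)-3-bromo-2,2-dimethyl-6-methylidenecyclohexyl]acetaldehyde; 32 ethyl 2-[bis(2,2,2-trifluoroethoxy)phosphoryl]propanoate
Product: 33 ethyl (2Z)-4-[(1R,3S)-3-bromo-2,2-dimethyl-6-methylidenecyclohexyl]-2-methylbut-2-enoate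
Conditions: KN(SiMe3)2, 18-crown-6, THF, −78 °C
Reagents that add atoms: ethyl 2-[bis(2,2,2-trifluoroethoxy)phosphoryl]propanoate, CCOC(=O)C(C)P(=O)(OCC(F)(F)F)OCC(F)(F)F
Why: Still–Gennari olefination, in which the bis(trifluoroethyl)phosphonate anion with a dissociated potassium counter-ion eliminates under kinetic control, which should set the trisubstituted (Z)-alkene with the ester cis to the ring-bearing CH2.

**Step 17**
Reactants: 33 ethyl (2Z)-4-[(1R,3S)-3-bromo-2,2-dimethyl-6-methylidenecyclohexyl]-2-methylbut-2-enoate; 20 N,O-dimethylhydroxylamine hydrochloride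
Product: 34 (2Z)-4-[(1R,3S)-3-bromo-2,2-dimethyl-6-methylidenecyclohexyl]-N-methoxy-N,2-dimethylbut-2-enamide
Conditions: i-PrMgCl, THF, −20 °C
Reagents that add atoms: N,O-dimethylhydroxylamine hydrochloride, CNOC.Cl
Why: Magnesium amide aminolysis of the ester (Weinreb amide formation) at low temperature should preserve the (Z)-geometry and the secondary neopentyl bromide.

**Step 18**
Reactants: 34 (2Z)-4-[(1R,3S)-3-bromo-2,2-dimethyl-6-methylidenecyclohexyl]-N-methoxy-N,2-dimethylbut-2-enamide; 35 dibromomethane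
Product: 36 (3Z)-1-bromo-5-[(1R,3S)-3-bromo-2,2-dimethyl-6-methylidenecyclohexyl]-3-methylpent-3-en-2-one
Conditions: MeLi·LiBr, THF/Et2O, −78 °C (Barbier mode); aq. NH4Cl at −78 °C
Reagents that add atoms: dibromomethane, BrCBr
Why: Homologation of the Weinreb amide with bromomethyllithium made in situ by bromine–lithium exchange, in which 1,2-addition gives a tetrahedral intermediate that is stable at −78 °C and releases the bromomethyl ketone only on quench.

**Step 19**
Reactants: 36 (3Z)-1-bromo-5-[(1R,3S)-3-bromo-2,2-dimethyl-6-methylidenecyclohexyl]-3-methylpent-3-en-2-one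
Product: 37 (2S,3Z)-1-bromo-5-[(1R,3S)-3-bromo-2,2-dimethyl-6-methylidenecyclohexyl]-3-methylpent-3-en-2-ol
Conditions: (S)-2-methyl-CBS-oxazaborolidine (1.0 equiv), catecholborane, toluene, −78 °C; MeOH, pH 7 work-up
Reagents that add atoms: none
Why: Corey–Bakshi–Shibata reduction with the trisubstituted alkenyl group as the large and CH2Br as the small substituent, so the (S)-oxazaborolidine should give the (2S)-bromohydrin (catalyst control), and the neutral work-up avoids closure to the epoxide.

**Compound list**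
1 | but-3-yn-1-ol | C#CCCO | starting material
2 | tert-butylchlorodiphenylsilane | CC(C)(C)[Si](Cl)(c1ccccc1)c1ccccc1 | starting material
3 | tert-butyl(but-3-yn-1-yloxy)diphenylsilane | C#CCCO[Si](c1ccccc1)(c1ccccc1)C(C)(C)C | intermediate
4 | paraformaldehyde (formaldehyde source) | C=O | starting material
5 | {4-[(tert-butyldiphenylsilyl)oxy]but-1-yn-1-yl}lithium | [Li]C#CCCO[Si](c1ccccc1)(c1ccccc1)C(C)(C)C | intermediate
6 | 5-[(tert-butyldiphenylsilyl)oxy]pent-2-yn-1-ol | OCC#CCCO[Si](c1ccccc1)(c1ccccc1)C(C)(C)C | intermediate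
7 | (2E)-5-[(tert-butyldiphenylsilyl)oxy]pent-2-en-1-ol | OC/C=C/CCO[Si](c1ccccc1)(c1ccccc1)C(C)(C)C | intermediate
8 | methyl chloroformate | COC(=O)Cl | starting material
9 | (2E)-5-[(tert-butyldiphenylsilyl)oxy]pent-2-en-1-yl methyl carbonate | COC(=O)OC/C=C/CCO[Si](c1ccccc1)(c1ccccc1)C(C)(C)C | intermediate
10 | 1-methoxy-2-methyl-1-(trimethylsilyloxy)prop-1-ene | COC(O[Si](C)(C)C)=C(C)C | starting material
11 | methyl (3R)-3-{2-[(tert-butyldiphenylsilyl)oxy]ethyl}-2,2-dimethylpent-4-enoate | COC(=O)C(C)(C)[C@@H](C=C)CCO[Si](c1ccccc1)(c1ccccc1)C(C)(C)C | intermediate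
12 | ozone | [O-][O+]=O | starting material
13 | methyl (3S)-5-[(tert-butyldiphenylsilyl)oxy]-2,2-dimethyl-3-(1,2,4-trioxolan-3-yl)pentanoate | COC(=O)C(C)(C)[C@@H](C1OCOO1)CCO[Si](c1ccccc1)(c1ccccc1)C(C)(C)C | intermediate
14 | methyl (3S)-5-[(tert-butyldiphenylsilyl)oxy]-3-formyl-2,2-dimethylpentanoate | COC(=O)C(C)(C)[C@@H](C=O)CCO[Si](c1ccccc1)(c1ccccc1)C(C)(C)C | intermediate
15 | dimethyl (1-diazo-2-oxopropyl)phosphonate | COP(=O)(OC)C(=[N+]=[N-])C(C)=O | starting material
16 | methyl (3R)-5-[(tert-butyldiphenylsilyl)oxy]-3-ethynyl-2,2-dimethylpentanoate | COC(=O)C(C)(C)[C@@H](C#C)CCO[Si](c1ccccc1)(c1ccccc1)C(C)(C)C | intermediate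
17 | 9-iodo-9-borabicyclo[3.3.1]nonane | IB1C2CCCC1CCC2 | starting material
18 | methyl (3S,4Z)-5-(9-borabicyclo[3.3.1]nonan-9-yl)-3-{2-[(tert-butyldiphenylsilyl)oxy]ethyl}-4-iodo-2,2-dimethylpent-4-enoate | COC(=O)C(C)(C)[C@@H](/C(I)=C/B1C2CCCC1CCC2)CCO[Si](c1ccccc1)(c1ccccc1)C(C)(C)C | intermediate
19 | methyl (3S)-3-{2-[(tert-butyldiphenylsilyl)oxy]ethyl}-4-iodo-2,2-dimethylpent-4-enoate | COC(=O)C(C)(C)[C@@H](C(I)=C)CCO[Si](c1ccccc1)(c1ccccc1)C(C)(C)C | intermediate
20 | N,O-dimethylhydroxylamine hydrochloride | CNOC.Cl | starting material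
21 | (3S)-3-{2-[(tert-butyldiphenylsilyl)oxy]ethyl}-4-iodo-N-methoxy-N,2,2-trimethylpent-4-enamide | CON(C)C(=O)C(C)(C)[C@@H](C(I)=C)CCO[Si](c1ccccc1)(c1ccccc1)C(C)(C)C | intermediate
22 | vinylmagnesium bromide | C=C[Mg]Br | starting material
23 | (5S)-5-{2-[(tert-butyldiphenylsilyl)oxy]ethyl}-6-iodo-4,4-dimethylhepta-1,6-dien-3-one | C=CC(=O)C(C)(C)[C@@H](C(I)=C)CCO[Si](c1ccccc1)(c1ccccc1)C(C)(C)C | intermediate
24 | (3R,5S)-5-{2-[(tert-butyldiphenylsilyl)oxy]ethyl}-6-iodo-4,4-dimethylhepta-1,6-dien-3-ol | C=C[C@@H](O)C(C)(C)[C@@H](C(I)=C)CCO[Si](c1ccccc1)(c1ccccc1)C(C)(C)C | intermediate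
25 | 9-borabicyclo[3.3.1]nonane | B1C2CCCC1CCC2 | starting material
26 | 9-[(3R,5S)-3-(9-borabicyclo[3.3.1]nonan-9-yloxy)-5-{2-[(tert-butyldiphenylsilyl)oxy]ethyl}-6-iodo-4,4-dimethylhept-6-en-1-yl]-9-borabicyclo[3.3.1]nonane | C(CB1C2CCCC1CCC2)[C@@H](OB1C2CCCC1CCC2)C(C)(C)[C@@H](C(I)=C)CCO[Si](c1ccccc1)(c1ccccc1)C(C)(C)C | intermediate
27 | (1R,3R)-3-{2-[(tert-butyldiphenylsilyl)oxy]ethyl}-2,2-dimethyl-4-methylidenecyclohexan-1-ol | C=C1CC[C@@H](O)C(C)(C)[C@@H]1CCO[Si](c1ccccc1)(c1ccccc1)C(C)(C)C | intermediate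
28 | tetrabromomethane | BrC(Br)(Br)Br | starting material
29 | tert-butyl{2-[(1R,3S)-3-bromo-2,2-dimethyl-6-methylidenecyclohexyl]ethoxy}diphenylsilane | C=C1CC[C@H](Br)C(C)(C)[C@@H]1CCO[Si](c1ccccc1)(c1ccccc1)C(C)(C)C | intermediate
30 | 2-[(1R,3S)-3-bromo-2,2-dimethyl-6-methylidenecyclohexyl]ethan-1-ol | C=C1CC[C@H](Br)C(C)(C)[C@@H]1CCO | intermediate
31 | [(1R,3S)-3-bromo-2,2-dimethyl-6-methylidenecyclohexyl]acetaldehyde | C=C1CC[C@H](Br)C(C)(C)[C@@H]1CC=O | intermediate
32 | ethyl 2-[bis(2,2,2-trifluoroethoxy)phosphoryl]propanoate | CCOC(=O)C(C)P(=O)(OCC(F)(F)F)OCC(F)(F)F | starting material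
33 | ethyl (2Z)-4-[(1R,3S)-3-bromo-2,2-dimethyl-6-methylidenecyclohexyl]-2-methylbut-2-enoate | C=C1CC[C@H](Br)C(C)(C)[C@@H]1C/C=C(/C)C(=O)OCC | intermediate
34 | (2Z)-4-[(1R,3S)-3-bromo-2,2-dimethyl-6-methylidenecyclohexyl]-N-methoxy-N,2-dimethylbut-2-enamide | C=C1CC[C@H](Br)C(C)(C)[C@@H]1C/C=C(/C)C(=O)N(C)OC | intermediate
35 | dibromomethane | BrCBr | starting material
36 | (3Z)-1-bromo-5-[(1R,3S)-3-bromo-2,2-dimethyl-6-methylidenecyclohexyl]-3-methylpent-3-en-2-one | C=C1CC[C@H](Br)C(C)(C)[C@@H]1C/C=C(/C)C(=O)CBr | intermediate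
37 | (2S,3Z)-1-bromo-5-[(1R,3S)-3-bromo-2,2-dimethyl-6-methylidenecyclohexyl]-3-methylpent-3-en-2-ol | C=C1CC[C@H](Br)C(C)(C)[C@@H]1C/C=C(/C)[C@H](O)CBr | target

**Step count and risks**
Total step count: 19. Longest linear sequence: 19 (fully linear from but-3-yn-1-ol).

Steps most likely to fail:

Step 13 (Appel reaction). The axial oxyphosphonium group may be lost by anti-periplanar E2 elimination to the cyclohexene, or backside attack at the neopentyl carbon may not occur. The fallback forms the C–H bond, not the C–Br bond, last. It sets out from 27: Dess–Martin oxidation gives (3R)-3-{2-[(tert-butyldiphenylsilyl)oxy]ethyl}-2,2-dimethyl-4-methylidenecyclohexan-1-one F1; hydrazine hydrate in EtOH gives [(3R)-3-{2-[(tert-butyldiphenylsilyl)oxy]ethyl}-2,2-dimethyl-4-methylidenecyclohexylidene]hydrazine F2; CuBr2/LiOt-Bu in THF converts the hydrazone into tert-butyl{2-[(1R)-3,3-dibromo-2,2-dimethyl-6-methylidenecyclohexyl]ethoxy}diphenylsilane F3; mono-reduction with Bu3SnH (1 equiv), Et3B/air, toluene, −78 °C should deliver hydrogen to the α-bromo radical on the ring face remote from the C1 substituent, which leaves bromine cis to that substituent, and the route is rejoined at 29.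

Step 11 (CBS reduction of the vinyl ketone). Facial discrimination between the vinyl and the tert-alkyl flank may be insufficient, or conjugate reduction of the vinyl ketone may compete. The fallback goes through an ynone, whose two flanks differ strongly. It sets out from 21: lithium (trimethylsilyl)acetylide gives (5S)-5-{2-[(tert-butyldiphenylsilyl)oxy]ethyl}-6-iodo-4,4-dimethyl-1-(trimethylsilyl)hept-6-en-1-yn-3-one F4; asymmetric transfer hydrogenation (RuCl[(S,S)-TsDPEN](p-cymene) or its mirror image, whichever gives this alcohol, i-PrOH) gives (3S,5S)-5-{2-[(tert-butyldiphenylsilyl)oxy]ethyl}-6-iodo-4,4-dimethyl-1-(trimethylsilyl)hept-6-en-1-yn-3-ol F5; K2CO3/MeOH removes the alkynyl silyl group to give (3R,5S)-5-{2-[(tert-butyldiphenylsilyl)oxy]ethyl}-6-iodo-4,4-dimethylhept-6-en-1-yn-3-ol F6; hydrozirconation with Cp2Zr(H)Cl and protonolysis turns the ethynyl into the vinyl group, and the route is rejoined at 24.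

Step 5 (allylic alkylation). Branched selectivity or enantioselectivity may erode with this alkyl-substituted carbonate, or activation of the silyl ketene acetal may be sluggish. The fallback uses a sigmatropic rearrangement and a resolution. It sets out from 7: isobutyryl chloride/pyridine gives (2E)-5-[(tert-butyldiphenylsilyl)oxy]pent-2-en-1-yl 2-methylpropanoate F7; Ireland–Claisen rearrangement (LiN(i-Pr)2, Me3SiCl, THF, −78 → 60 °C; aqueous acid) forms the same CH–CMe2 bond and gives rac-3-{2-[(tert-butyldiphenylsilyl)oxy]ethyl}-2,2-dimethylpent-4-enoic acid F8; Me3SiCHN2/MeOH gives methyl rac-3-{2-[(tert-butyldiphenylsilyl)oxy]ethyl}-2,2-dimethylpent-4-enoate F9; preparative chromatography on a chiral stationary phase delivers the (3R)-enantiomer, and the route is rejoined at 11.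

**Further compounds**
F1 | step 13 | (3R)-3-{2-[(tert-butyldiphenylsilyl)oxy]ethyl}-2,2-dimethyl-4-methylidenecyclohexan-1-one | C=C1CCC(=O)C(C)(C)[C@@H]1CCO[Si](c1ccccc1)(c1ccccc1)C(C)(C)C
F2 | step 13 | [(3R)-3-{2-[(tert-butyldiphenylsilyl)oxy]ethyl}-2,2-dimethyl-4-methylidenecyclohexylidene]hydrazine | C=C1CCC(=NN)C(C)(C)[C@@H]1CCO[Si](c1ccccc1)(c1ccccc1)C(C)(C)C
F3 | step 13 | tert-butyl{2-[(1R)-3,3-dibromo-2,2-dimethyl-6-methylidenecyclohexyl]ethoxy}diphenylsilane | C=C1CCC(Br)(Br)C(C)(C)[C@@H]1CCO[Si](c1ccccc1)(c1ccccc1)C(C)(C)C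
F4 | step 11 | (5S)-5-{2-[(tert-butyldiphenylsilyl)oxy]ethyl}-6-iodo-4,4-dimethyl-1-(trimethylsilyl)hept-6-en-1-yn-3-one | C[Si](C)(C)C#CC(=O)C(C)(C)[C@@H](C(I)=C)CCO[Si](c1ccccc1)(c1ccccc1)C(C)(C)C
F5 | step 11 | (3S,5S)-5-{2-[(tert-butyldiphenylsilyl)oxy]ethyl}-6-iodo-4,4-dimethyl-1-(trimethylsilyl)hept-6-en-1-yn-3-ol | C[Si](C)(C)C#C[C@@H](O)C(C)(C)[C@@H](C(I)=C)CCO[Si](c1ccccc1)(c1ccccc1)C(C)(C)C
F6 | step 11 | (3R,5S)-5-{2-[(tert-butyldiphenylsilyl)oxy]ethyl}-6-iodo-4,4-dimethylhept-6-en-1-yn-3-ol | C#C[C@@H](O)C(C)(C)[C@@H](C(I)=C)CCO[Si](c1ccccc1)(c1ccccc1)C(C)(C)C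
F7 | step 5 | (2E)-5-[(tert-butyldiphenylsilyl)oxy]pent-2-en-1-yl 2-methylpropanoate | CC(C)C(=O)OC/C=C/CCO[Si](c1ccccc1)(c1ccccc1)C(C)(C)C
F8 | step 5 | rac-3-{2-[(tert-butyldiphenylsilyl)oxy]ethyl}-2,2-dimethylpent-4-enoic acid | OC(=O)C(C)(C)C(C=C)CCO[Si](c1ccccc1)(c1ccccc1)C(C)(C)C
F9 | step 5 | methyl rac-3-{2-[(tert-butyldiphenylsilyl)oxy]ethyl}-2,2-dimethylpent-4-enoate | COC(=O)C(C)(C)C(C=C)CCO[Si](c1ccccc1)(c1ccccc1)C(C)(C)C
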